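The earlier runs and the new flask were generated by integration for an exercise, and the scatter is random.

**Reading times.** Read at 5.0 min and again at 8.0 s, the flask of solid substrate is asked for one ratio: the share [isomer of the product A]/([isomer of the product A]+[target]).

| flask | solid substrate | remark | time |
|---|---|---|---|
| epsilon | 0.10 M | run made earlier |  |
| eta | 0.15 M | run made earlier |  |
| flask | 0.20 M |  | 5.0 min |

| run | time / min | isomer of the product A / % | target / % | solid substrate / % |
|---|---|---|---|---|
| epsilon | 0.250 | 2.5 | 4.5 | 88.1 |
| epsilon | 0.833 | 7.8 | 15.8 | 63.5 |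
| epsilon | 1.33 | 11.8 | 24.9 | 44.1 |
| epsilon | 2.00 | 16.3 | 35.1 | 21.9 |
| epsilon | 3.00 | 20.0 | 43.8 | 0.3 |
| epsilon | 4.00 | 18.9 | 41.7 | 0 |
| epsilon | 5.00 | 18.4 | 40.5 | 0.4 |
| eta | 0.417 | 2.7 | 5.4 | 87.0 |
| eta | 0.667 | 4.1 | 8.7 | 79.7 |
| eta | 1.00 | 6.2 | 12.6 | 70.7 |
| eta | 1.33 | 8.0 | 16.6 | 62.9 |
| eta | 2.00 | 11.0 | 23.2 | 48.2 |
| eta | 3.00 | 14.6 | 31.1 | 28.0 |
| eta | 5.00 | 17.9 | 40.3 | 0.4 |

(standard deviation of a reading: 0.3 percentage points)

- solid, in amounts per volume of the solution: solid substrate
- at the start none of the solid substrate is in solution

- share of isomer of the product A in isomer of the product A plus target at 8.0 s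
- share of isomer of the product A in isomer of the product A plus target at 5.0 min

**A held pair.** In the epsilon run the solid substrate reads 0.3 % at 3.00 min. From then until 5.00 min the isomer of the product A keeps 92.0 % of its amount and the target keeps 92.5 %. Two species losing equal fractions read as a pair in quick exchange, whose ratio follows the equilibrium constants of that exchange and not the total (thermodynamic control). The last epsilon reading gives the held share, the value of the ratio such a pair keeps: 31.2 %.

**Own reckoning.** The eta run, with solid substrate still at 28.0 % at 3.00 min, already reads a share of 31.9 %, which is 0.71 percentage points from the held share. The reckoning here for the 0.20 M flask at 5.0 min is therefore the held share itself. For 8.0 s it offers nothing, since the earliest reading, at 0.250 min, comes later.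

**The forecast.** The forecast gives 33.7 % at 8.0 s and 30.6 % at 5.0 min, holding that “the share seems to fall with time only while solid is present”. Its late value lies below the held share.

**The result.** The flask gives 29.0 % at 8.0 s and 31.3 % at 5.0 min, both within the forecast's margins. The isomer of the product A goes back to starting material with a half-life of 0.55 min, short against the 5.0 min. With 21.8 % of solid substrate still present, the flask stands 0.100 points from the held share and 0.70 points above the forecast.

    2 starting material → self-condensation product (k = 0.645 L mol⁻¹ s⁻¹)
    starting material ⇌ isomer of the product A (K = 2.70, k = 0.0563 s⁻¹)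
    solid substrate ⇌ starting material, rate k3*(cs3 - [starting material]) while solid is left; crystals form when [starting material] > cs3 (solubility = 18.0 mM, k = 0.0531 s⁻¹)
    target ⇌ isomer of the product B (K = 0.420, k = 0.0531 s⁻¹)
    starting material ⇌ target (K = 6.00, k = 0.157 s⁻¹)

**Second flask.** With 0.12 M of solid substrate, the held share gives 31.2 % at 5.0 min. The computed value for that flask is 31.1 %.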